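Atom labels used throughout (these are not compound numbers): C1 = methyl-bearing ring-fusion carbon, C2 and C3 = the CH2 groups of the five-membered ring, C4 = isopropyl carbinol carbon, C5 = ring-fusion CH, C6 = ester-bearing carbon, C7 = CH2, C8=C9 = ring alkene (methyl on C8), C10 = CH2 next to C1. Compound numbers 1–22 are those of the steps and of the compound list.

## The problem

Target 22 is the salicylate of a daucane diol: a cyclopentane (C1–C5) trans-fused along C1–C5 to a cycloheptene (C1, C5–C10). Four contiguous stereocentres must be set: the all-carbon quaternary C1, the tertiary alcohol C4, the fusion hydrogen on C5 (anti to the C1 methyl) and the equatorial acyloxy group on C6 (H6 anti to H5). C1 and C4 lie 1,3 across the five-membered ring and cannot easily control each other, so one has to be brought in in absolute form and the other tied to it by a reagent. Together they can then control C5. The C4 hydroxyl, which sits 1,3 to C6 and on the same ring face as the C5–C6 bond, can control C6. Three features limit the chemistry: the tertiary alcohol is β to C6 (retro-aldol cleavage or dehydration once C6 is a carbonyl), the C8=C9 bond is β,γ to C6 (it slips into conjugation with a C6 ketone under base), and the phenolic ester is sensitive to hydroxide and to acyl transfer. The enabling feature is that the seven-membered ring is a cyclohepta-1,4-diene in disguise. C8=C9 is already present, and an oxygen on C6 is the retron for a C5=C6 bond. C1=C5–C6 then maps onto a vinylcarbene and C7–C10 onto isoprene, joined through a cis-divinylcyclopropane.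

## Retrosynthesis

**22 ⇒ 20 + 21.** The acyl–oxygen bond of the ester is cut first. Leaving it to the end keeps the phenolic ester out of every C–C bond-forming and basic step. The tertiary C4 hydroxyl of diol 20 needs no protection, because only the secondary alkoxide can be acylated. Benzodioxinone 21 carries the salicyloyl group with its phenol masked as an acetonide that falls away during the acyl transfer. The forward reaction must acylate a hindered secondary alcohol without touching the configuration at C6.

**20 ⇒ 18.** The C6–H bond is cut, so the carbinol goes back to β-hydroxy ketone 18. This is preferred to carrying a C6 oxygen stereocentre through the synthesis, because the C4 hydroxyl of 18 can deliver hydride to the face of the carbonyl that an external reagent cannot reach (the axial C1 methyl blocks it). The precursor has one stereocentre fewer. The forward reduction must be internal, and the medium must not be basic, or C8=C9 would migrate and the aldol would reverse.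

**18 ⇒ 17 ⇒ 13 ⇒ 12.** The C6 carbonyl oxygen is traced back to a carboxyl carbon (ketone ⇐ enamine ⇐ isocyanate ⇐ acid ⇐ ester). This removes the C5 stereocentre and turns the problem into a tetrasubstituted unsaturated ester 12, the pattern a vinyl diazoacetate leaves behind. The alternative of keeping the carboxyl carbon in the target's skeleton does not exist, so a C-to-O exchange is unavoidable, and the Curtius route does it in two operations. The forward sequence asks that C5 be protonated from the face anti to the C1 methyl. The silyl ether is therefore kept on through hydrolysis (17) and removed afterwards (18). It also stops the C4 oxygen from lactonising onto the C6 carboxyl of 13.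

**12 ⇒ 8 + 9 (via 11 and 10).** The bonds C1–C10 and C6–C7 are cut, which is the retron of a cyclopropanation–Cope sequence. This cut is preferred to its neighbours because it puts both ring alkenes where later steps need them. It also places the quaternary C1 at a terminus of the rearranging system and makes the C8 methyl and C7–C10 a commodity diene, isoprene 9. The precursor 8 is a monocyclic diazoester with a single stereocentre. The forward reaction must choose the methyl-substituted alkene of 9, give the cis-divinylcyclopropane 11, and transfer the catalyst-set configuration to C1 through the boat transition state.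

**8 ⇒ 6 + 7.** The C5–C6 bond between the ring alkene and the diazo carbon is cut. A palladium coupling of vinyl iodide 6 with ethyl diazoacetate 7 makes this bond and keeps the diazo group in one step. The usual alternative, diazo transfer onto a vinylacetic ester, would need a separate C–C bond formation first. The coupling must tolerate a tetrasubstituted iodide.

**6 ⇒ 5 ⇒ 4 ⇒ 2 + 3, and 2 ⇒ 1.** The O–Si bond, then the C4–isopropyl bond, then the C–I bond are cut. Iodoenone 2 uses one functional group twice: the carbonyl accepts the isopropyl group from 3 to become C4, and the iodide is the handle for C5–C6. The racemic carbinol 4 is resolved to 5 at this smallest and cheapest stage. The addition must be a clean 1,2-addition without iodine–metal exchange, and enone 1 is a bulk chemical.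

## Roads not taken

**Alternative 1:** The cut is C3–C4, closing the five-membered ring last. A cationic rhodium bisphosphine catalyst would insert into the formyl C–H bond of the cycloheptene aldehyde A2 (formyl on C5, vinyl on C1) and add it across the vinyl group to give the trans-fused C4 ketone A1.
- Merits: ring closure of 4-pentenals to cyclopentanones is reliable and atom-economical. The C4 ketone of A1 should take the isopropyl group from the face anti to the C5–C6 bond and the C1 methyl, which is the target's configuration at C4.
- Better than the chosen plan in one respect: C4 would be set by substrate control with no resolution, and C5 and C6 would be fixed before the ring closes.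
- Weak points: all the difficulty moves into A2, a cycloheptene with three contiguous stereocentres. Its quaternary C1 sits next to an epimerisable formyl-bearing C5, and the β-silyloxy aldehyde can eliminate or decarbonylate under the catalyst. The seven-membered ring itself is not addressed.
- What the chosen plan sets against it: it builds the seven-membered ring and C1 in a single step from a trivially made cyclopentene and isoprene.

**Alternative 2:** The cut is C1–C5, made by a 1,2-shift. A boron Lewis acid would open the C4–C5 epoxide of the trans-decalin epoxy silyl ether A4 at C5 while C1 migrates from C6 to C5, giving the β-hydroxy ketone A3, which is identical with 18.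
- Merits: decalins are easy to assemble, and the shift is stereospecific (inversion at C5). A3 arrives with C4 and C5 correct, two steps from the target.
- Better than the chosen plan in one respect: C5 comes from a stereospecific migration, whereas the chosen plan has to rely on a face-selective protonation in step 8.
- Weak points: A4 needs four stereocentres, including an isopropyl-bearing epoxide carbon and an angular silyloxy group. Both C1 and C7 are attached to C6, and which migrates depends on antiperiplanarity in a rigid ring system. The Lewis acid meets a product that can dehydrate or conjugate.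
- What the chosen plan sets against it: a much shorter path to its key precursor 8, four steps from 1.

**Alternative 3:** The cut is a one-carbon insertion (C7). A silylated diazomethane reagent with a Lewis acid would add to the C8 carbonyl of the proline-derived hydrindenone A6, and migration of the alkenyl carbon C6 would give the ring-expanded β,γ-unsaturated ketone A5.
- Merits: A6 is available in quantity and in absolute form from an organocatalytic aldol cyclisation.
- Better than the chosen plan in one respect: the absolute configuration of C1 is settled in the first step, without a resolution and without a chiral metal catalyst.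
- Weak points: A5 still lacks the C8 methyl, the C8=C9 bond, the C6 oxygen, the isopropyl group and the C4 carbinol. Each must be added with its own regiochemical or facial question (enolisation of the C8 ketone towards C7 or C9, hydration of C5=C6, oxidation and isopropyl addition at C4). The expansion itself can give the alkyl-migration isomer or a double homologation.
- What the chosen plan sets against it: the diene brings the C8 methyl and C8=C9 in the ring-forming step, and the route stays at eleven steps.

Key step: step 6

Assumption: the stereocontrol that Rh2(DOSP)4 (dirhodium tetrakis[N-(4-dodecylphenylsulfonyl)prolinate]) shows with simple vinyldiazoacetates and monosubstituted alkenes is taken to hold for 8 and the 1,1-disubstituted alkene of isoprene. Which hand of the catalyst is needed is to be established on the first run.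

## Route

Step 1
Reactants: 1 3-methylcyclopent-2-en-1-one
Product: 2 2-iodo-3-methylcyclopent-2-en-1-one
Conditions: I2, pyridine, CH2Cl2, 0 °C → rt
Reagents that add atoms: iodine, II
Why: α-Iodination of an enone by conjugate addition of pyridine, iodination of the enolate and loss of pyridine (addition–elimination α-halogenation); the β-methyl group slows the reaction but does not change its course.

Step 2
Reactants: 2 2-iodo-3-methylcyclopent-2-en-1-one; 3 isopropylmagnesium chloride
Product: 4 rac-2-iodo-3-methyl-1-(propan-2-yl)cyclopent-2-en-1-ol
Conditions: CeCl3 (dried), THF, −78 °C; aq. NH4Cl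
Reagents that add atoms: none
Why: Organocerium 1,2-addition to a ketone; the weakly basic, oxophilic isopropylcerium reagent should add to the carbonyl faster than it enolises the ketone, transfers a β-hydride or exchanges with the vinyl iodide, and the carbinol forms as the racemate.

Step 3
Reactants: 4 rac-2-iodo-3-methyl-1-(propan-2-yl)cyclopent-2-en-1-ol
Product: 5 (1R)-2-iodo-3-methyl-1-(propan-2-yl)cyclopent-2-en-1-ol
Conditions: preparative supercritical-fluid chromatography, amylose tris(3,5-dimethylphenylcarbamate) phase, CO2/i-PrOH
Reagents that add atoms: none
Why: Resolution of enantiomers on a chiral stationary phase, placed at the smallest compound of the route so that the discarded half costs least; the (R)-enantiomer has the spatial arrangement of C4 in the target, and the iodine atom should allow the assignment by anomalous-dispersion crystallography.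

Step 4
Reactants: 5 (1R)-2-iodo-3-methyl-1-(propan-2-yl)cyclopent-2-en-1-ol
Product: 6 triethyl{[(1R)-2-iodo-3-methyl-1-(propan-2-yl)cyclopent-2-en-1-yl]oxy}silane
Conditions: Et3SiOTf, 2,6-lutidine, CH2Cl2, −78 → 0 °C
Reagents that add atoms: triethylsilyl trifluoromethanesulfonate, CC[Si](CC)(CC)OS(=O)(=O)C(F)(F)F
Why: Silylation of a hindered tertiary alcohol with a silyl triflate and a non-nucleophilic base; the ether blocks O–H insertion in step 6 and lactonisation in step 7, shields one face of C5 in step 8, and the stereocentre is not involved.

Step 5
Reactants: 6 triethyl{[(1R)-2-iodo-3-methyl-1-(propan-2-yl)cyclopent-2-en-1-yl]oxy}silane; 7 ethyl diazoacetate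
Product: 8 ethyl 2-diazo-2-[(5R)-2-methyl-5-(propan-2-yl)-5-(triethylsilyloxy)cyclopent-1-en-1-yl]acetate
Conditions: Pd(PPh3)4 (cat.), Et3N, n-Bu4NBr, MeCN, rt
Reagents that add atoms: none
Why: Cross-coupling of a vinyl iodide with the C–H bond of a diazoester under zerovalent palladium, with the diazo group retained (oxidative addition, base-assisted palladation of the diazo carbon, reductive elimination), a known route to vinyldiazoacetates; 8 is used at once because vinyldiazo compounds can close to 3H-pyrazoles on standing.

Step 6
Reactants: 8 ethyl 2-diazo-2-[(5R)-2-methyl-5-(propan-2-yl)-5-(triethylsilyloxy)cyclopent-1-en-1-yl]acetate; 9 isoprene (2-methylbuta-1,3-diene)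
Product: 12 ethyl (3R,8aR)-6,8a-dimethyl-3-(propan-2-yl)-3-(triethylsilyloxy)-1,2,3,5,8,8a-hexahydroazulene-4-carboxylate, via dirhodium carbenoid 10 (not isolated), via cis-divinylcyclopropane 11 (not isolated)
Conditions: Rh2(DOSP)4 (1 mol %, enantiomer that gives the (3R,8aR) product), 9 (10 equiv), hexanes, slow addition of 8, −40 °C → rt; then toluene, 110 °C, sealed tube
Reagents that add atoms: none
Why: Rh2(DOSP)4 takes N2 out of 8, and the donor/acceptor carbenoid 10 adds to the methyl-substituted double bond of isoprene in a concerted but asynchronous [2+1] step, the terminal CH2 (C7) bonding first while positive charge develops on the tertiary allylic carbon C8; the sequence is the known tandem cyclopropanation/Cope rearrangement (formal [4+3] cycloaddition) of cyclic vinyldiazoacetates with 1,3-dienes. Carbenoids of this class place an alkene substituent cis to the donor group, and of the two groups on C8 the vinyl group is expected to take this place, so that in 11 it is cis to the cyclopentenyl group on C6. The three-membered ring thus closes by carbene addition (C6–C7 and C6–C8), and the seven-membered ring by a [3,3]-sigmatropic shift through the boat transition state, the only one open to a cis-divinylcyclopropane, in which C6–C8 breaks as C1–C10 forms (ring enlargement from three to seven atoms). The one new stereocentre that survives is the quaternary C1: the prolinate ligands fix the configuration of C6 and C8 in 11 by choosing the face of the carbenoid, and the boat geometry hands this on to C1, with C10 arriving on the cyclopentene face anti to the silyloxy group. The methyl group on C1 points into the boat and slows the sigmatropic step, hence the heating once the carbenoid has been consumed. The step needs regioselectivity for the 1,1-disubstituted alkene of isoprene (secured by its higher nucleophilicity), chemoselectivity for intermolecular addition over C–H insertion (large excess of diene, hydrocarbon solvent, slow addition of 8) and face selectivity (catalyst); because C4 is already homochiral, material with the wrong sense at C1 would be a diastereomer and could be removed by chromatography.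

Step 7
Reactants: 12 ethyl (3R,8aR)-6,8a-dimethyl-3-(propan-2-yl)-3-(triethylsilyloxy)-1,2,3,5,8,8a-hexahydroazulene-4-carboxylate
Product: 13 (3R,8aR)-6,8a-dimethyl-3-(propan-2-yl)-3-(triethylsilyloxy)-1,2,3,5,8,8a-hexahydroazulene-4-carboxylic acid
Conditions: LiOH·H2O, THF/MeOH/H2O, 50 °C; then 1 M HCl to pH 3, 0 °C
Reagents that add atoms: lithium hydroxide, [Li+].[OH-]
Why: Ester saponification by acyl–oxygen cleavage; the flanked tertiary silyl ether should resist aqueous hydroxide, and it must stay because a free C4 hydroxyl would close onto the C6 carboxyl as a butenolide.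

Step 8
Reactants: 13 (3R,8aR)-6,8a-dimethyl-3-(propan-2-yl)-3-(triethylsilyloxy)-1,2,3,5,8,8a-hexahydroazulene-4-carboxylic acid
Product: 17 (3R,3aR,8aR)-6,8a-dimethyl-3-(propan-2-yl)-3-(triethylsilyloxy)-2,3,3a,5,8,8a-hexahydroazulen-4(1H)-one, via acyl azide 14 (not isolated), via vinyl isocyanate 15 (not isolated), via enamine 16 (not isolated)
Conditions: (PhO)2P(O)N3, Et3N, toluene, 0 °C → rt, then 80 °C; then THF, 1 M aq. HCl, 0 °C
Reagents that add atoms: water, O; diphenylphosphoryl azide, [N-]=[N+]=NP(=O)(Oc1ccccc1)Oc1ccccc1 (its nitrogen is found in 14, 15 and 16 only)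
Why: Curtius rearrangement: acyl azide 14 loses N2 with migration of C6 to nitrogen to give vinyl isocyanate 15, and cold dilute acid hydrolyses it through the carbamic acid to enamine 16, which is protonated at C5 and hydrolysed to the ketone. The proton should enter C5 from the face anti to the C1 methyl and to the silyloxy group, whose silicon is expected to lie over that face (anti to the isopropyl group), so that the C5–C6 bond ends cis to oxygen and the ring fusion is trans. The short, cold acid treatment is chosen so that the hindered silyl ether survives until C5 is set and C8=C9 stays out of conjugation.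

Step 9
Reactants: 17 (3R,3aR,8aR)-6,8a-dimethyl-3-(propan-2-yl)-3-(triethylsilyloxy)-2,3,3a,5,8,8a-hexahydroazulen-4(1H)-one
Product: 18 (3R,3aR,8aR)-3-hydroxy-6,8a-dimethyl-3-(propan-2-yl)-2,3,3a,5,8,8a-hexahydroazulen-4(1H)-one
Conditions: HF·pyridine, pyridine, THF, 0 °C → rt
Reagents that add atoms: none
Why: Fluoride-mediated cleavage of a silyl ether under buffered, non-basic conditions; base is avoided because it would invite retro-aldol opening of the β-hydroxy ketone and migration of C8=C9 into conjugation, and C5 is not enolised under these conditions.

Step 10
Reactants: 18 (3R,3aR,8aR)-3-hydroxy-6,8a-dimethyl-3-(propan-2-yl)-2,3,3a,5,8,8a-hexahydroazulen-4(1H)-one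
Product: 20 (3R,3aS,4S,8aR)-6,8a-dimethyl-3-(propan-2-yl)-1,2,3,3a,4,5,8,8a-octahydroazulene-3,4-diol, via alkoxyborohydride 19 (not isolated)
Conditions: Me4NBH(OAc)3, MeCN/AcOH, −30 → 0 °C
Reagents that add atoms: none
Why: Hydroxyl-directed reduction of a β-hydroxy ketone (Evans–Saksena reduction): the C4 hydroxyl exchanges onto boron to give 19, and hydride is delivered within a six-membered transition state to the carbonyl face on which the C4 oxygen lies. The trans ring fusion holds that oxygen pseudo-axial above C6, so hydride should enter anti to H5 and the C6 hydroxyl comes out equatorial (4S in azulene numbering), whereas an external hydride would be pushed to the other face by the axial C1 methyl. The acidic medium leaves C8=C9 and the aldol linkage untouched.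

Step 11
Reactants: 20 (3R,3aS,4S,8aR)-6,8a-dimethyl-3-(propan-2-yl)-1,2,3,3a,4,5,8,8a-octahydroazulene-3,4-diol; 21 2,2-dimethyl-4H-1,3-benzodioxin-4-one
Product: 22 (3R,3aS,4S,8aR)-3-hydroxy-6,8a-dimethyl-3-(propan-2-yl)-1,2,3,3a,4,5,8,8a-octahydroazulen-4-yl 2-hydroxybenzoate
Conditions: NaN(SiMe3)2 (1.1 equiv), THF, 0 °C; then 21, 0 °C → rt; aq. NH4Cl
Reagents that add atoms: none
Why: Acyl transfer from a 1,3-benzodioxin-4-one to an alkoxide with loss of acetone, a known way to salicylate esters that needs no phenol protection; only the secondary C6 alkoxide should be acylated, the tertiary C4 hydroxyl being too hindered, and since the C6–O bond is not broken its configuration is retained.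

## Compound list

1 | 3-methylcyclopent-2-en-1-one | CC1=CC(=O)CC1 | starting material
2 | 2-iodo-3-methylcyclopent-2-en-1-one | CC1=C(I)C(=O)CC1 | intermediate
3 | isopropylmagnesium chloride | CC(C)[Mg]Cl | starting material
4 | rac-2-iodo-3-methyl-1-(propan-2-yl)cyclopent-2-en-1-ol | CC1=C(I)C(O)(C(C)C)CC1 | intermediate
5 | (1R)-2-iodo-3-methyl-1-(propan-2-yl)cyclopent-2-en-1-ol | CC1=C(I)[C@](O)(C(C)C)CC1 | intermediate
6 | triethyl{[(1R)-2-iodo-3-methyl-1-(propan-2-yl)cyclopent-2-en-1-yl]oxy}silane | CC1=C(I)[C@](O[Si](CC)(CC)CC)(C(C)C)CC1 | intermediate
7 | ethyl diazoacetate | CCOC(=O)C=[N+]=[N-] | starting material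
8 | ethyl 2-diazo-2-[(5R)-2-methyl-5-(propan-2-yl)-5-(triethylsilyloxy)cyclopent-1-en-1-yl]acetate | CCOC(=O)C(=[N+]=[N-])C1=C(C)CC[C@@]1(O[Si](CC)(CC)CC)C(C)C | intermediate
9 | isoprene (2-methylbuta-1,3-diene) | C=CC(C)=C | starting material
10 | dirhodium carbenoid formed from 8 by loss of N2 (rhodium drawn without its prolinate ligands; not isolated) | CCOC(=O)C(=[Rh])C1=C(C)CC[C@@]1(O[Si](CC)(CC)CC)C(C)C | intermediate
11 | ethyl (1S,2R)-2-ethenyl-2-methyl-1-[(5R)-2-methyl-5-(propan-2-yl)-5-(triethylsilyloxy)cyclopent-1-en-1-yl]cyclopropane-1-carboxylate (vinyl cis to cyclopentenyl; not isolated) | CCOC(=O)[C@@]1(C2=C(C)CC[C@@]2(O[Si](CC)(CC)CC)C(C)C)C[C@]1(C)C=C | intermediate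
12 | ethyl (3R,8aR)-6,8a-dimethyl-3-(propan-2-yl)-3-(triethylsilyloxy)-1,2,3,5,8,8a-hexahydroazulene-4-carboxylate | CC1=CC[C@@]2(C)CC[C@@](O[Si](CC)(CC)CC)(C(C)C)C2=C(C(=O)OCC)C1 | intermediate
13 | (3R,8aR)-6,8a-dimethyl-3-(propan-2-yl)-3-(triethylsilyloxy)-1,2,3,5,8,8a-hexahydroazulene-4-carboxylic acid | CC1=CC[C@@]2(C)CC[C@@](O[Si](CC)(CC)CC)(C(C)C)C2=C(C(O)=O)C1 | intermediate
14 | (3R,8aR)-6,8a-dimethyl-3-(propan-2-yl)-3-(triethylsilyloxy)-1,2,3,5,8,8a-hexahydroazulene-4-carbonyl azide (not isolated) | CC1=CC[C@@]2(C)CC[C@@](O[Si](CC)(CC)CC)(C(C)C)C2=C(C(=O)N=[N+]=[N-])C1 | intermediate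
15 | triethyl{[(3R,8aR)-4-isocyanato-6,8a-dimethyl-3-(propan-2-yl)-1,2,3,5,8,8a-hexahydroazulen-3-yl]oxy}silane (not isolated) | CC1=CC[C@@]2(C)CC[C@@](O[Si](CC)(CC)CC)(C(C)C)C2=C(N=C=O)C1 | intermediate
16 | (3R,8aR)-6,8a-dimethyl-3-(propan-2-yl)-3-(triethylsilyloxy)-1,2,3,5,8,8a-hexahydroazulen-4-amine (not isolated) | CC1=CC[C@@]2(C)CC[C@@](O[Si](CC)(CC)CC)(C(C)C)C2=C(N)C1 | intermediate
17 | (3R,3aR,8aR)-6,8a-dimethyl-3-(propan-2-yl)-3-(triethylsilyloxy)-2,3,3a,5,8,8a-hexahydroazulen-4(1H)-one | CC1=CC[C@@]2(C)CC[C@@](O[Si](CC)(CC)CC)(C(C)C)[C@@H]2C(=O)C1 | intermediate
18 | (3R,3aR,8aR)-3-hydroxy-6,8a-dimethyl-3-(propan-2-yl)-2,3,3a,5,8,8a-hexahydroazulen-4(1H)-one | CC1=CC[C@@]2(C)CC[C@@](O)(C(C)C)[C@@H]2C(=O)C1 | intermediate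
19 | tetramethylammonium diacetoxy(hydrido)borate bound through the C4 oxygen of 18 (not isolated) | CC1=CC[C@@]2(C)CC[C@@](O[BH-](OC(C)=O)OC(C)=O)(C(C)C)[C@@H]2C(=O)C1.C[N+](C)(C)C | intermediate
20 | (3R,3aS,4S,8aR)-6,8a-dimethyl-3-(propan-2-yl)-1,2,3,3a,4,5,8,8a-octahydroazulene-3,4-diol | CC1=CC[C@@]2(C)CC[C@@](O)(C(C)C)[C@@H]2[C@@H](O)C1 | intermediate
21 | 2,2-dimethyl-4H-1,3-benzodioxin-4-one | CC1(C)OC(=O)c2ccccc2O1 | starting material
22 | (3R,3aS,4S,8aR)-3-hydroxy-6,8a-dimethyl-3-(propan-2-yl)-1,2,3,3a,4,5,8,8a-octahydroazulen-4-yl 2-hydroxybenzoate | CC1=CC[C@@]2(C)CC[C@@](O)(C(C)C)[C@@H]2[C@@H](OC(=O)c2ccccc2O)C1 | target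

## Step count and least certain steps

Total: 11 steps. Longest linear sequence: 11 steps (1 → 22); 3, 7, 9 and 21 are purchased and enter in steps 2, 5, 6 and 11.

**Step 6 (key step).** Three processes may go wrong.
- The very hindered carbenoid 10 may react with itself, or insert into a C–H bond of its own silyl or isopropyl group, faster than it finds the diene.
- Addition may occur at the unsubstituted double bond of isoprene, which would leave the methyl group on C9.
- The sigmatropic step, slowed by the inward methyl group, may need temperatures at which the C6–C8 bond of 11 opens reversibly, which would erode the configuration handed on to C1.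

Fallback: keep the carbenoid and the Cope step but assemble 11 in stages from 8 with an alkene that has only one double bond, so that the regiochemical question disappears. Cyclopropanation of 2-methylprop-2-en-1-yl acetate (as co-solvent, Rh2(DOSP)4 of the appropriate hand) should give the cyclopropylmethyl acetate F1. Methanolysis (K2CO3, MeOH) gives the cyclopropylmethanol F2, and Dess–Martin oxidation gives the cyclopropanecarbaldehyde F3. Wittig methylenation (Ph3P=CH2, THF, −78 → 0 °C) returns to 11, which is heated on to 12 as in the main route.

**Step 8.** The likeliest failure is poor facial selectivity in the protonation of enamine 16 at C5, giving the cis-fused ketone. This could not be repaired afterwards, because any base or acid strong enough to enolise C5 would first enolise towards C7 and move C8=C9 into conjugation. Premature loss of the silyl group would remove the shielding on which the selectivity rests.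

Fallback, from 12: fluoride desilylation (n-Bu4NF, THF) lets the C4 oxygen close onto the C6 ester to give the butenolide F5. Conjugate reduction (Mg, MeOH) gives the saturated lactone F6, in which the necessarily cis fusion of the two five-membered rings forces H5 onto the isopropyl face, that is, anti to the C1 methyl. Hydroxylation of the lactone enolate (LiN(i-Pr)2, then 3-phenyl-2-(phenylsulfonyl)oxaziridine) gives the α-hydroxy lactone F7, and LiAlH4 gives the triol F8. NaIO4 cleaves the vicinal diol and returns to 18. The C6 configuration of F6–F8 is immaterial and is left open.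

**Step 5.** The oxidative-addition complex of the tetrasubstituted, doubly flanked iodide may be too crowded for palladation of the diazo carbon, so that the diazoester is consumed by decomposition instead.

Fallback, from 6: Reformatsky–Negishi coupling with BrZnCH2CO2Et (Pd(PPh3)4, THF, 60 °C) gives the β,γ-unsaturated ester F4. Regitz diazo transfer (4-acetamidobenzenesulfonyl azide, DBU, MeCN) then returns to 8.

**Step 10.** The tertiary, flanked C4 hydroxyl may exchange onto boron too slowly for internal delivery. Forcing the reaction would then open an undirected pathway in which hydride approaches from the unhindered equatorial direction and gives the axial alcohol.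

Fallback, from 18: dissolving-metal reduction (Li, NH3/THF, −78 °C, then NH4Cl). It proceeds through the ketyl and should lead to the thermodynamically preferred equatorial alcohol 20 whatever the direction of reagent approach. This fallback makes no new compound (F0).

**Step 11.** Acyl transfer to the hindered C6 alkoxide may be slow, and the phenoxide of the product may then attack a second molecule of 21.

Fallback, from 20: acylation with 2-(acetyloxy)benzoyl chloride (pyridine, DMAP, CH2Cl2) gives the O-acetylsalicylate F9. Selective aminolysis of the aryl acetate (pyrrolidine, CH2Cl2, 0 °C) then gives 22.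

## Further compounds

F1 | step 6 | ethyl 2-(acetyloxymethyl)-2-methyl-1-[(5R)-2-methyl-5-(propan-2-yl)-5-(triethylsilyloxy)cyclopent-1-en-1-yl]cyclopropane-1-carboxylate, configured as 11 with CH2OAc in place of the vinyl group (cis to cyclopentenyl) | CCOC(=O)[C@@]1(C2=C(C)CC[C@@]2(O[Si](CC)(CC)CC)C(C)C)C[C@]1(C)COC(C)=O
F2 | step 6 | ethyl 2-(hydroxymethyl)-2-methyl-1-[(5R)-2-methyl-5-(propan-2-yl)-5-(triethylsilyloxy)cyclopent-1-en-1-yl]cyclopropane-1-carboxylate, configured as F1 | CCOC(=O)[C@@]1(C2=C(C)CC[C@@]2(O[Si](CC)(CC)CC)C(C)C)C[C@]1(C)CO
F3 | step 6 | ethyl 2-formyl-2-methyl-1-[(5R)-2-methyl-5-(propan-2-yl)-5-(triethylsilyloxy)cyclopent-1-en-1-yl]cyclopropane-1-carboxylate, configured as F1 | CCOC(=O)[C@@]1(C2=C(C)CC[C@@]2(O[Si](CC)(CC)CC)C(C)C)C[C@]1(C)C=O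
F4 | step 5 | ethyl 2-[(5R)-2-methyl-5-(propan-2-yl)-5-(triethylsilyloxy)cyclopent-1-en-1-yl]acetate | CCOC(=O)CC1=C(C)CC[C@@]1(O[Si](CC)(CC)CC)C(C)C
F5 | step 8 | butenolide from 12: lactone between the C4 oxygen and the C6 carboxyl, C5=C6 retained, C1 and C4 as in 12 | CC1=CC[C@@]2(C)CC[C@]3(C(C)C)OC(=O)C(C1)=C23
F6 | step 8 | saturated lactone from F5, H5 cis to the isopropyl group and anti to the C1 methyl, C6 configuration open | CC1=CC[C@@]2(C)CC[C@]3(C(C)C)OC(=O)C(C1)[C@H]23
F7 | step 8 | 6-hydroxy derivative of lactone F6, C6 configuration open | CC1=CC[C@@]2(C)CC[C@]3(C(C)C)OC(=O)C(O)(C1)[C@H]23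
F8 | step 8 | triol from F7: C4 hydroxyl, C6 hydroxyl and C6 hydroxymethyl, trans-fused, C6 configuration open | CC1=CC[C@@]2(C)CC[C@@](O)(C(C)C)[C@@H]2C(O)(CO)C1
F0 | step 10 | none | none
F9 | step 11 | (3R,3aS,4S,8aR)-3-hydroxy-6,8a-dimethyl-3-(propan-2-yl)-1,2,3,3a,4,5,8,8a-octahydroazulen-4-yl 2-(acetyloxy)benzoate | CC1=CC[C@@]2(C)CC[C@@](O)(C(C)C)[C@@H]2[C@@H](OC(=O)c2ccccc2OC(C)=O)C1
A1 | alternative 1 | (3aS,4S,8aR)-4-(tert-butyldimethylsilyloxy)-6,8a-dimethyl-2,3a,4,5,8,8a-hexahydroazulen-3(1H)-one (trans-fused C4 ketone) | CC1=CC[C@@]2(C)CCC(=O)[C@@H]2[C@@H](O[Si](C)(C)C(C)(C)C)C1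
A2 | alternative 1 | 7-(tert-butyldimethylsilyloxy)-2-ethenyl-2,5-dimethylcyclohept-4-ene-1-carbaldehyde, configured as the target at C1, C5 and C6 | CC1=CC[C@@](C)(C=C)[C@H](C=O)[C@@H](O[Si](C)(C)C(C)(C)C)C1
A3 | alternative 2 | (3R,3aR,8aR)-3-hydroxy-6,8a-dimethyl-3-(propan-2-yl)-2,3,3a,5,8,8a-hexahydroazulen-4(1H)-one (identical with 18) | CC1=CC[C@@]2(C)CC[C@@](O)(C(C)C)[C@@H]2C(=O)C1
A4 | alternative 2 | trans-decalin in which C1 (angular methyl) is bonded to C6 (angular triethylsilyloxy), C4–C5 is an epoxide with the isopropyl group on C4, and C8=C9 carries the C8 methyl | CC1=CC[C@@]2(C)CC[C@]3(C(C)C)O[C@@H]3[C@]2(O[Si](CC)(CC)CC)C1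
A5 | alternative 3 | 3-(tert-butyldimethylsilyloxy)-8a-methyl-2,3,5,7,8,8a-hexahydroazulen-6(1H)-one (C5=C6, C8 ketone) | O=C1CC[C@@]2(C)CC[C@H](O[Si](C)(C)C(C)(C)C)C2=CC1
A6 | alternative 3 | 1-(tert-butyldimethylsilyloxy)-7a-methyl-1,2,3,6,7,7a-hexahydro-5H-inden-5-one | O=C1CC[C@@]2(C)CC[C@H](O[Si](C)(C)C(C)(C)C)C2=C1
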